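**Retrosynthetic overview**
- Oxane ring: (S)-linalool 1 → vinyl bromo-oxane 2 by a catalyst-controlled 6-endo bromoetherification, which forms the ring C–O bond and sets the C–Br centre (key step).
- Cyclohexane: bought as limonene diol 3. The secondary carbinol is inverted to the bromide through cyclic sulfate 5 (via sulfite 4), giving the cis bromohydrin 7 (via sulfate monoester 6).
- Handle: the isopropenyl group of 7 is C–H borylated to the (E)-alkenyl boronate 8.
- Diene: 8 + 2 → target 9 by oxidative Heck vinylation (central C–C bond of the pentadienyl linker).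
- Ring order: the cyclohexane is preformed in 3; the oxane is the only ring made (step 1).

Assumption: (S)-(+)-linalool 1 and (1S,2S,4R)-limonene-1,2-diol 3 are bought as single enantiomers (≥98% ee).

The target ring carries Br cis to the tertiary OH (Br, Me and side chain equatorial; OH axial). Bromonium or epoxide opening on the cyclohexene would give the trans isomer, so the bromide is introduced by SN2 inversion on the trans diol instead.

**Step 1**
Reactants: 1 (S)-(+)-linalool, (3S)-3,7-dimethylocta-1,6-dien-3-ol
Product: 2 (3R,6S)-3-bromo-6-ethenyl-2,2,6-trimethyloxane (Br cis to the 6-methyl; chair with Br and vinyl equatorial)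
Conditions: NBS (1.1 equiv), 3,3′-bis(2,4,6-triisopropylphenyl)-BINOL N-[3,5-bis(trifluoromethyl)phenyl]thiophosphoramide (10 mol %), 4 Å MS, toluene/CH2Cl2 3:1, −60 °C
Reagents that add atoms: N-bromosuccinimide, O=C1CCC(=O)N1Br
Why: Proposed new method: the chiral thiophosphoramide acts as a Lewis base at sulfur, takes Br+ from NBS (its N–H hydrogen-bonds the imide carbonyl) and delivers it to one face of the electron-rich trisubstituted C6=C7 bond, the vinyl group being far less nucleophilic; the unsymmetrical bromiranium ion carries its charge at tertiary C7, so the tertiary hydroxyl, hydrogen-bonded to the catalyst–succinimidate ion pair, closes anti to bromine in the Markovnikov 6-endo mode through a chair with Br and vinyl equatorial, forming the ring C–O bond and setting C3 as R while the carbinol centre (S) is carried over unchanged; the substrate has almost no facial bias of its own, so the catalyst decides, and the catalyst antipode that gives 3R is picked in a two-run screen; closest known reaction type: chiral Lewis-base (P=S) catalysed enantioselective bromonium-initiated polyene cyclization and chiral-acid/Lewis-base bromocycloetherification of primary alkenols, neither shown for a tertiary homoprenyl carbinol closing 6-endo.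

**Step 2**
Reactants: 3 (1S,2S,4R)-1-methyl-4-(prop-1-en-2-yl)cyclohexane-1,2-diol (trans-diaxial diol)
Product: 5 (3aS,6R,7aS)-3a-methyl-6-(prop-1-en-2-yl)hexahydro-1,3,2-benzodioxathiole 2,2-dioxide (trans-fused cyclic sulfate), via cyclic sulfite 4 (not isolated)
Conditions: SOCl2 (1.3 equiv), Et3N (3 equiv), CH2Cl2, 0 °C; then RuCl3·3H2O (0.5 mol %), NaIO4 (1.3 equiv), MeCN/H2O, 0 °C, 10 min, 2-propanol quench
Reagents that add atoms: thionyl chloride, O=S(Cl)Cl; sodium periodate NaIO4, [Na+].[O-]I(=O)(=O)=O
Why: Sharpless cyclic sulfate synthesis: the diol closes to the trans-fused sulfite through the flipped chair with both oxygens equatorial (attack of the tertiary OH at sulfur outruns epoxide closure at carbon), and RuO4 formed in situ oxidises the sulfite sulfur within minutes at 0 °C, before the 1,1-disubstituted alkene is cleaved; no stereocentre is touched.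

**Step 3**
Reactants: 5 cyclic sulfate
Product: 7 (1S,2R,4R)-2-bromo-1-methyl-4-(prop-1-en-2-yl)cyclohexan-1-ol, via lithium bromo sulfate monoester 6 (not isolated)
Conditions: LiBr (2 equiv), THF, 45 °C; then H2SO4 (cat.), H2O (2 equiv), THF, 23 °C
Reagents that add atoms: lithium bromide LiBr, [Li+].[Br-]
Why: Cyclic sulfate opening (SN2): bromide attacks the secondary carbon anti to its C–O bond and inverts C2 from S to R, while the tertiary oxygen stays tied up as the sulfate monoester and cannot close to the epoxide; acid hydrolysis of the monoester cleaves S–O, not C–O, so C1 keeps its configuration and the cis bromohydrin results.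

**Step 4**
Reactants: 7 cis bromohydrin
Product: 8 (1S,2R,4R)-2-bromo-1-methyl-4-[(E)-1-(4,4,5,5-tetramethyl-1,3,2-dioxaborolan-2-yl)prop-1-en-2-yl]cyclohexan-1-ol
Conditions: B2pin2 (1.1 equiv), trans-RhCl(CO)(PPh3)2 (5 mol %), toluene/MeCN 3:1, 80 °C; aqueous work-up
Reagents that add atoms: bis(pinacolato)diboron, CC1(C)OB(OC1(C)C)B1OC(C)(C)C(C)(C)O1
Why: Rhodium-catalysed dehydrogenative borylation: a Rh–Bpin species inserts the 1,1-disubstituted alkene with boron at CH2, and β-hydride elimination from the CH2Bpin carbon gives the trisubstituted alkenyl boronate, E because Bpin ends trans to the bulkier cyclohexyl group; the ring stereocentres, the secondary bromide and the tertiary alcohol are spectators.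

**Step 5**
Reactants: 8 alkenyl boronate and 2 vinyl bromo-oxane (1.5 equiv)
Product: 9 (1S,2R,4R)-2-bromo-4-[(2E,4E)-5-[(2S,5R)-5-bromo-2,6,6-trimethyloxan-2-yl]penta-2,4-dien-2-yl]-1-methylcyclohexan-1-ol (CNP0199463.1)
Conditions: Pd(OAc)2 (10 mol %), 1,2-bis(phenylsulfinyl)ethane (10 mol %), 1,4-benzoquinone (2 equiv), AcOH (4 equiv), dioxane, 45 °C
Reagents that add atoms: none
Why: Oxidative boron-Heck (Heck–Mizoroki-type) vinylation: transmetalation of 8 to divalent palladium with retention of the E geometry, insertion of the terminal vinyl group of 2 with the alkenyl group going to CH2, and syn β-hydride elimination give the new E double bond, the quaternary oxane carbon offering no allylic hydrogen for isomerisation; benzoquinone reoxidises zerovalent palladium and no stereocentre is touched.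

**Compound list**
1 | (S)-(+)-linalool, (3S)-3,7-dimethylocta-1,6-dien-3-ol | C=C[C@@](C)(O)CCC=C(C)C | starting material
2 | (3R,6S)-3-bromo-6-ethenyl-2,2,6-trimethyloxane | C=C[C@]1(C)CC[C@@H](Br)C(C)(C)O1 | intermediate
3 | (1S,2S,4R)-1-methyl-4-(prop-1-en-2-yl)cyclohexane-1,2-diol | CC(=C)[C@@H]1CC[C@](C)(O)[C@@H](O)C1 | starting material
4 | (3aS,6R,7aS)-3a-methyl-6-(prop-1-en-2-yl)hexahydro-1,3,2-benzodioxathiole 2-oxide (both sulfur epimers) | CC(=C)[C@@H]1CC[C@]2(C)OS(=O)O[C@H]2C1 | intermediate
5 | (3aS,6R,7aS)-3a-methyl-6-(prop-1-en-2-yl)hexahydro-1,3,2-benzodioxathiole 2,2-dioxide | CC(=C)[C@@H]1CC[C@]2(C)OS(=O)(=O)O[C@H]2C1 | intermediate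
6 | lithium (1S,2R,4R)-2-bromo-1-methyl-4-(prop-1-en-2-yl)cyclohexyl sulfate | CC(=C)[C@@H]1CC[C@](C)(OS(=O)(=O)[O-])[C@H](Br)C1.[Li+] | intermediate
7 | (1S,2R,4R)-2-bromo-1-methyl-4-(prop-1-en-2-yl)cyclohexan-1-ol | CC(=C)[C@@H]1CC[C@](C)(O)[C@H](Br)C1 | intermediate
8 | (1S,2R,4R)-2-bromo-1-methyl-4-[(E)-1-(4,4,5,5-tetramethyl-1,3,2-dioxaborolan-2-yl)prop-1-en-2-yl]cyclohexan-1-ol | C/C(=C\B1OC(C)(C)C(C)(C)O1)[C@@H]1CC[C@](C)(O)[C@H](Br)C1 | intermediate
9 | (1S,2R,4R)-2-bromo-4-[(2E,4E)-5-[(2S,5R)-5-bromo-2,6,6-trimethyloxan-2-yl]penta-2,4-dien-2-yl]-1-methylcyclohexan-1-ol | C/C(=C\C=C\[C@]1(C)CC[C@@H](Br)C(C)(C)O1)[C@@H]1CC[C@](C)(O)[C@H](Br)C1 | target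

**Step count:** 5 steps in total. Longest linear sequence: 4 steps (3 → 5 → 7 → 8 → 9); step 1 is a one-step side branch that joins at step 5.

**Steps most likely to fail**

Step 1 (proposed new method). The catalyst may fail to control the bromonium face, or 5-exo closure to the tetrahydrofuran may compete. Fallback with known chemistry, setting out from 1 and coming back at 2: give up catalyst control and treat 1 with stoichiometric 2,4,4,6-tetrabromocyclohexa-2,5-dienone in MeNO2 at 0 °C, the established reagent for closing 3-bromo-2,2,6-trimethyloxane rings. This gives 2 together with its C3 epimer (3S,6S)-3-bromo-6-ethenyl-2,2,6-trimethyloxane F1 and tetrahydrofuran isomers; 2 is isolated by chromatography and the route continues unchanged.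

Step 3. In the trans-fused sulfate the bromide must enter syn-axial to the isopropenyl group, so the SN2 opening may be slow, and the tertiary sulfate may ionise and eliminate instead. Fallback, setting out from 3 and coming back at 7 (it also avoids the RuO4 oxidation of step 2): MeC(OMe)3 with catalytic pyridinium p-toluenesulfonate in CH2Cl2 converts 3 into the cyclic orthoacetate (3aS,6R,7aS)-2-methoxy-2,3a-dimethyl-6-(prop-1-en-2-yl)hexahydro-1,3-benzodioxole F2. Acetyl bromide at 0 °C then opens the derived acetoxonium ion at the secondary carbon with inversion to give (1S,2R,4R)-2-bromo-1-methyl-4-(prop-1-en-2-yl)cyclohexyl acetate F3. i-Bu2AlH in CH2Cl2 at −78 °C removes the tertiary acetate and gives 7.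

Step 4. The borylation may give allyl boronate isomers or E/Z mixtures, or the catalyst may be slowed by the free alcohol and the alkyl bromide. Fallback, setting out from 7 and coming back at 8: ozonolysis (O3, CH2Cl2/MeOH, −78 °C, then Me2S) gives the methyl ketone 1-[(1R,3R,4S)-3-bromo-4-hydroxy-4-methylcyclohexyl]ethan-1-one F4. Boron-Wittig olefination with bis[(pinacolato)boryl]methane and lithium 2,2,6,6-tetramethylpiperidide (excess, THF, −78 to 23 °C) gives 8 with Bpin trans to the cyclohexyl group. Any epimerisation next to the ketone is harmless because the required all-equatorial isomer is the thermodynamic one.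

**Further compounds**
F1 | step 1 | (3S,6S)-3-bromo-6-ethenyl-2,2,6-trimethyloxane | C=C[C@]1(C)CC[C@H](Br)C(C)(C)O1
F2 | step 3 | (3aS,6R,7aS)-2-methoxy-2,3a-dimethyl-6-(prop-1-en-2-yl)hexahydro-1,3-benzodioxole (both C2 epimers) | CC(=C)[C@@H]1CC[C@]2(C)OC(C)(OC)O[C@H]2C1
F3 | step 3 | (1S,2R,4R)-2-bromo-1-methyl-4-(prop-1-en-2-yl)cyclohexyl acetate | CC(=C)[C@@H]1CC[C@](C)(OC(C)=O)[C@H](Br)C1
F4 | step 4 | 1-[(1R,3R,4S)-3-bromo-4-hydroxy-4-methylcyclohexyl]ethan-1-one | CC(=O)[C@@H]1CC[C@](C)(O)[C@H](Br)C1
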